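The target grows slowly in teal and ochre and reaches 10.1% and 12.0% of the starting material charged, so the amount of starting material left at a given time is the number to follow.

| flask | starting material | partner | protic impurity | free catalyst | remark | time |
|---|---|---|---|---|---|---|
| teal | 0.20 M | 0.48 equiv | 0.20 M | 0.66 mol% | run made earlier |  |
| ochre | 0.20 M | 0.94 equiv | 0.20 M | 0.66 mol% | run made earlier |  |
| delta | 0.20 M | 0.950 equiv | 0.200 M | 0.66 mol% |  | 2.5 min |
| theta | 0.20 M | 1.20 equiv | 0.200 M | 0.66 mol% |  | 2.5 min |

| run | time / s | catalyst intermediate E / % | catalyst intermediate D / % | starting material / % | target / % |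
|---|---|---|---|---|---|
| teal | 10.0 | 1.2 | 0 | 96.2 | 2.3 |
| teal | 15.0 | 0 | 0 | 94.0 | 3.5 |
| teal | 25.0 | 0 | 1.3 | 91.3 | 2.9 |
| teal | 40.0 | 0 | 1.6 | 83.9 | 4.6 |
| teal | 60.0 | 0.1 | 0.3 | 79.2 | 5.8 |
| teal | 80.0 | 0 | 0 | 71.1 | 10.1 |
| ochre | 10.0 | 0 | 1.9 | 94.2 | 1.5 |
| ochre | 15.0 | 0 | 0 | 93.0 | 3.3 |
| ochre | 25.0 | 0 | 0.3 | 89.0 | 7.1 |
| ochre | 40.0 | 0.7 | 0.7 | 82.4 | 6.2 |
| ochre | 60.0 | 0.3 | 0 | 78.5 | 10.0 |
| ochre | 80.0 | 0.6 | 0.3 | 69.8 | 12.0 |

(scatter of a reading: 1 percentage point)

- the numbers in the tables scatter by 1 percentage point (one standard deviation)

- which of these there is most of at the end, counted by the starting material in it, delta (target / catalyst intermediate E / catalyst intermediate D / starting material)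
- which of these there is most of at the end, counted by the starting material in it, theta (target / catalyst intermediate E / catalyst intermediate D / starting material)
- amount of the one of these that there is most of at the end, in percent of the starting material charged, delta
- amount of the one of these that there is most of at the end, in percent of the starting material charged, theta

In the first instants, at 10.0 s, teal holds 96.2% starting material and ochre 94.2%, and at no reading does catalyst intermediate D or E stand above 1.9%, against a scatter of 1 percentage point. In the middle, at 40.0 s, the runs read 83.9% and 82.4%, although ochre has twice the partner of teal, a difference of 1.5 points against a scatter of 1 point on each reading. At the last reading, 71.1% and 69.8% stand, and these give the survival constant, the logarithm of charge over what is left, divided by the time, averaged over both runs: 0.263 min⁻¹, an apparent pseudo-first-order constant read from the readings.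

On this reckoning, 51.8% of the starting material is left at 2.5 min, in delta and theta alike. The last reading of ochre shows a share of 0.397 of its loss as target, which gives an estimate of 19.1% target, less than the starting material left. Putting that answer back in, with one partner reckoned as spent per target, delta is estimated to keep 0.759 equivalents of partner, more than teal was charged with, so the second round of this reckoning keeps the constant as it was, for theta too.

The forecast names starting material for delta and starting material for theta, at 50% and 50%, a little below this reckoning: “Starting material is therefore the largest component in both runs, essentially independent of partner.”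

The flasks give starting material at 50.2% in delta, with target at 23.0%, and starting material at 48.8% in theta, with target at 24.7%.

    partner + free catalyst → catalyst intermediate A (k = 4.36 M⁻¹ s⁻¹)
    catalyst intermediate A → catalyst intermediate B (k = 2.46 s⁻¹)
    catalyst intermediate B → by-product + catalyst intermediate C (k = 2.21 s⁻¹)
    starting material + catalyst intermediate C ⇌ catalyst intermediate D (K = 2.40 M⁻¹, k = 17.9 M⁻¹ s⁻¹)
    catalyst intermediate D → catalyst intermediate E (k = 250 s⁻¹)
    catalyst intermediate E ⇌ free catalyst + target (K = 0.120 M, k = 4.30 s⁻¹)
    2 catalyst intermediate B ⇌ resting dimer, settled at all times (K = 8450 M⁻¹)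
    starting material → decomposition product (k = 1.49 × 10⁻⁵ s⁻¹)
    starting material + protic impurity → quenched substrate (k = 0.0141 M⁻¹ s⁻¹)

In delta at 2.50 min, the turning of starting material and protic impurity into quenched substrate has a half-life of 5.6 min, which is a constant of 0.124 min⁻¹, about half of the survival constant. Quenched substrate there stands at 26.4%, more than the target. For delta read at 1.0 min, the survival constant gives 76.9%, and that flask holds 76.3% starting material.

The runs are simulated with constants of no real substance; scatter was added.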